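Everything rests on making ring D last, from a pyrone. Ring D is a 1,4-phenylene whose only substituents are the ether oxygen on C3 of ring C and, para to it, the benzylic carbon that leads to C1 of the dibenzofuran; an aryloxyacetylene and a 5-acyl-2-pyrone give exactly this pattern after cycloaddition and loss of CO2. In step 13 the tethered alkyne adds across pyrone C3 and C6, so one operation forms both new C–C bonds of ring D, converts the ynol ether into the diaryl ether and closes the 18-membered ring. The precursor 25 is a 3-methoxydibenzofuran with a coumalyl ketone on its C1 methylene and, at C7, the ethylene-linked ring C carrying methoxy and ethynyloxy groups.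

Key step: step 13

Remark: the target is achiral (no stereocentre, no stereodefined double bond); dibenzofuran locants are used (O = position 5; ring D arm on C1, oxygen on C3, ring C arm on C7), and ring C is the catechol-type ring.

Step 1
Reactants: 1 methyl 3,5-dimethoxybenzoate
Product: 2 methyl 2-bromo-3,5-dimethoxybenzoate
Conditions: NBS, MeCN, 0 °C to rt
Reagents that add atoms: N-bromosuccinimide, O=C1CCC(=O)N1Br
Why: Electrophilic aromatic bromination should occur at C2 (equivalent to C6), para to one methoxy group and ortho to the other, and not at the crowded C4 between the two methoxy groups, which places the halogen at the future biaryl carbon next to the C1 carbon substituent.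

Step 2
Reactants: 2 methyl 2-bromo-3,5-dimethoxybenzoate; 3 (4-chloro-2-fluorophenyl)boronic acid
Product: 4 methyl 2-(4-chloro-2-fluorophenyl)-3,5-dimethoxybenzoate
Conditions: Pd(PPh3)4 (5 mol%), K2CO3, DME/H2O, 85 °C
Reagents that add atoms: none
Why: Suzuki–Miyaura coupling in which the triphenylphosphine catalyst should insert into the C–Br bond only, so that the chloride (handle for C7) and the fluoride (leaving group for the furan closure) are carried through.

Step 3
Reactants: 4 methyl 2-(4-chloro-2-fluorophenyl)-3,5-dimethoxybenzoate
Product: 5 methyl 2-(4-chloro-2-fluorophenyl)-3,5-dihydroxybenzoate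
Conditions: BBr3, CH2Cl2, −78 °C to rt; then H2O
Reagents that add atoms: none
Why: Lewis-acid cleavage of aryl methyl ethers (BBr3 demethylation) frees both phenols, since the two methoxy groups cannot be differentiated here, while the ester, C–F and C–Cl bonds should survive; the phenol not needed for ring closure is re-methylated in step 4.

Step 4
Reactants: 5 methyl 2-(4-chloro-2-fluorophenyl)-3,5-dihydroxybenzoate
Product: 7 methyl 7-chloro-3-methoxydibenzofuran-1-carboxylate, via potassium 7-chloro-1-(methoxycarbonyl)dibenzofuran-3-olate 6 (not isolated)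
Conditions: K2CO3, NMP, 150 °C; then MeI, 40 °C
Reagents that add atoms: iodomethane, CI
Why: Intramolecular nucleophilic aromatic substitution, in which only the phenoxide ortho to the biaryl bond can reach the C–F carbon and close the furan, followed by Williamson methylation in the same pot of the remaining phenoxide and of any carboxylate formed by ester cleavage.

Step 5
Reactants: 8 isovanillin (3-hydroxy-4-methoxybenzaldehyde); 9 methyltriphenylphosphonium bromide
Product: 11 2-methoxy-5-vinylphenol, via methylenetriphenylphosphorane 10 (not isolated)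
Conditions: KOt-Bu (2.5 equiv of ylide), THF, 0 °C to rt
Reagents that add atoms: none
Why: Wittig methylenation, with excess ylide to allow for deprotonation of the phenol, whose phenoxide is meta to the aldehyde and therefore does not deactivate it by resonance.

Step 6
Reactants: 11 2-methoxy-5-vinylphenol; 7 methyl 7-chloro-3-methoxydibenzofuran-1-carboxylate
Product: 13 methyl 7-[2-(3-hydroxy-4-methoxyphenyl)ethyl]-3-methoxydibenzofuran-1-carboxylate, via bis(9-BBN) adduct of the vinylphenol 12 (not isolated)
Conditions: 9-BBN (2.3 equiv), THF, 0 °C to rt; then 7, Pd(OAc)2 (3 mol%), SPhos, K3PO4, H2O, 65 °C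
Reagents that add atoms: none
Why: Anti-Markovnikov hydroboration of the styrene (the phenol takes up a further equivalent of borane as a borinate that the aqueous base hydrolyses) followed by B-alkyl Suzuki–Miyaura coupling, for which the electron-rich biarylphosphine allows oxidative addition into the aryl chloride, gives the saturated two-carbon bridge directly.

Step 7
Reactants: 13 methyl 7-[2-(3-hydroxy-4-methoxyphenyl)ethyl]-3-methoxydibenzofuran-1-carboxylate; 14 trichloroethylene
Product: 16 methyl 7-(2-{3-[(E)-1,2-dichloroethenyloxy]-4-methoxyphenyl}ethyl)-3-methoxydibenzofuran-1-carboxylate, via dichloroacetylene 15 (not isolated)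
Conditions: K2CO3, DMF, 70 °C
Reagents that add atoms: none
Why: Base-mediated elimination of HCl from trichloroethylene and anti addition of the phenoxide to the dichloroacetylene so formed should give the (E)-1,2-dichlorovinyl ether, the ester and the ethers being inert to carbonate at this temperature.

Step 8
Reactants: 16 methyl 7-(2-{3-[(E)-1,2-dichloroethenyloxy]-4-methoxyphenyl}ethyl)-3-methoxydibenzofuran-1-carboxylate
Product: 17 [7-(2-{3-[(E)-1,2-dichloroethenyloxy]-4-methoxyphenyl}ethyl)-3-methoxydibenzofuran-1-yl]methanol
Conditions: i-Bu2AlH, CH2Cl2, −78 to 0 °C; aq. potassium sodium tartrate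
Reagents that add atoms: none
Why: Hydride reduction of the ester to the primary benzylic alcohol, placed here because an ester would not survive n-BuLi in step 9, while the chlorinated enol ether is inert to the aluminium hydride at low temperature.

Step 9
Reactants: 17 [7-(2-{3-[(E)-1,2-dichloroethenyloxy]-4-methoxyphenyl}ethyl)-3-methoxydibenzofuran-1-yl]methanol
Product: 19 {7-[2-(3-ethynyloxy-4-methoxyphenyl)ethyl]-3-methoxydibenzofuran-1-yl}methanol, via dilithium alkoxide acetylide 18 (not isolated)
Conditions: n-BuLi (3.3 equiv), THF, −78 to −40 °C; then H2O, −78 °C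
Reagents that add atoms: none
Why: Dehydrochlorination of the 1,2-dichlorovinyl ether and chlorine–lithium exchange on the resulting chloroalkyne (the standard ynol ether synthesis from trichloroethylene adducts) give the lithium aryloxyacetylide, protonated on quench, the first equivalent of base having turned the hydroxyl group into an inert alkoxide.

Step 10
Reactants: 19 {7-[2-(3-ethynyloxy-4-methoxyphenyl)ethyl]-3-methoxydibenzofuran-1-yl}methanol
Product: 21 1-(chloromethyl)-7-[2-(3-ethynyloxy-4-methoxyphenyl)ethyl]-3-methoxydibenzofuran, via benzylic mesylate 20 (not isolated)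
Conditions: MsCl, 2,4,6-collidine, LiCl, DMF, 0 °C
Reagents that add atoms: lithium chloride, [Li+].[Cl-]
Why: One-pot mesylation and SN2 displacement by chloride under collidine-buffered conditions that should spare the acid-sensitive ynol ether; C1 is meta to both ring A oxygens, so the product is an ordinary, not an over-activated, benzylic chloride.

Step 11
Reactants: 22 coumalic acid
Product: 23 coumalyl chloride (2-oxo-2H-pyran-5-carbonyl chloride)
Conditions: (COCl)2, DMF (cat.), CH2Cl2, rt; volatiles removed
Reagents that add atoms: oxalyl chloride, ClC(=O)C(=O)Cl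
Why: Standard acid chloride formation with oxalyl chloride and catalytic DMF, to which the pyrone ring is stable; evaporation removes HCl before the coupling.

Step 12
Reactants: 21 1-(chloromethyl)-7-[2-(3-ethynyloxy-4-methoxyphenyl)ethyl]-3-methoxydibenzofuran; 23 coumalyl chloride
Product: 25 5-({7-[2-(3-ethynyloxy-4-methoxyphenyl)ethyl]-3-methoxydibenzofuran-1-yl}acetyl)-2H-pyran-2-one, via benzylic zinc chloride 24 (not isolated)
Conditions: Zn dust, LiCl, THF, 25 °C; then added to 23, Pd(PPh3)4 (5 mol%), THF, 0 °C
Reagents that add atoms: none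
Why: LiCl-promoted zinc insertion into the benzylic C–Cl bond gives a reagent too weakly basic to deprotonate the terminal alkyne, and the zerovalent-palladium-catalysed Negishi acylation of the acid chloride (inverse addition) should be much faster than uncatalysed addition of the zinc reagent to the pyrone.

Step 13
Reactants: 25 5-({7-[2-(3-ethynyloxy-4-methoxyphenyl)ethyl]-3-methoxydibenzofuran-1-yl}acetyl)-2H-pyran-2-one
Product: 27 macrocyclic bridge ketone of asterelin A dimethyl ether (C=O on the bridge carbon attached to ring D), via bridged bicyclic lactone 26 (not isolated)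
Conditions: o-xylene (about 0.5 mM, syringe-pump addition), 2,6-di-tert-butyl-4-methylpyridine (0.2 equiv), 140 °C
Reagents that add atoms: none
Why: Inverse-electron-demand Diels–Alder reaction followed by retro-Diels–Alder loss of CO2: the electron-rich ynol ether adds across C3 and C6 of the electron-poor 5-acyl-2-pyrone to give the 2-oxabicyclo[2.2.2]octadienone 26, which expels CO2 and leaves ring D aromatic. The closest known reactions are the cycloaddition–decarboxylation of coumalic esters with ynol ethers, enol ethers and ynamines to para-substituted benzoates, and intramolecular pyrone–alkyne cycloadditions used to close strained cyclophanes. Ring D closes in the (4+2) mode from pyrone carbons C3–C6 and the two alkyne carbons; the 18-membered ring closes through the same two bonds in the type 2 intramolecular mode (tether from the acyl group on the internal diene carbon C5 to the ynol ether oxygen), so the macrocycle is first spanned by a boat-shaped bicyclic diene and the strain of bridging the 1,4-positions is offset by CO2 extrusion and the gain of aromaticity. No stereocentre is created in 27, because the two bridgehead centres of 26 disappear with CO2. The step needs para and not meta regiochemistry, which the matched polarisation should secure (the nucleophilic terminal CH bonds to C6, which is β to the ketone and δ to the lactone carbonyl, and the oxygen-bearing carbon bonds to C3), and it needs cyclisation to outrun oligomerisation, for which slow addition into hot solvent at high dilution and a hindered pyridine as acid scavenger are used.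

Step 14
Reactants: 27 macrocyclic bridge ketone of asterelin A dimethyl ether
Product: 28 asterelin A dimethyl ether
Conditions: Et3SiH, CF3CO2H, CH2Cl2, 0 °C to rt
Reagents that add atoms: none
Why: Ionic hydrogenation, in which protonation of the aryl ketone, hydride transfer from the silane, ionisation of the carbinol to a benzylic cation stabilised by the para-aryloxy group of ring D and a second hydride transfer give the methylene group, while aryl ethers and the dibenzofuran are inert.

Step 15
Reactants: 28 asterelin A dimethyl ether
Product: 29 asterelin A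
Conditions: BBr3, CH2Cl2, −78 to 0 °C; then H2O
Reagents that add atoms: none
Why: BBr3 demethylation of the two aryl methyl ethers, under which the diaryl ether and the dibenzofuran C–O bonds should not be cleaved and no stereocentre is at stake.

Compound list

1 | methyl 3,5-dimethoxybenzoate | COC(=O)c1cc(OC)cc(OC)c1 | starting material
2 | methyl 2-bromo-3,5-dimethoxybenzoate | COC(=O)c1cc(OC)cc(OC)c1Br | intermediate
3 | (4-chloro-2-fluorophenyl)boronic acid | OB(O)c1ccc(Cl)cc1F | starting material
4 | methyl 2-(4-chloro-2-fluorophenyl)-3,5-dimethoxybenzoate | COC(=O)c1cc(OC)cc(OC)c1-c1ccc(Cl)cc1F | intermediate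
5 | methyl 2-(4-chloro-2-fluorophenyl)-3,5-dihydroxybenzoate | COC(=O)c1cc(O)cc(O)c1-c1ccc(Cl)cc1F | intermediate
6 | potassium 7-chloro-1-(methoxycarbonyl)dibenzofuran-3-olate (not isolated) | COC(=O)c1cc([O-])cc2oc3cc(Cl)ccc3c12.[K+] | intermediate
7 | methyl 7-chloro-3-methoxydibenzofuran-1-carboxylate | COC(=O)c1cc(OC)cc2oc3cc(Cl)ccc3c12 | intermediate
8 | isovanillin (3-hydroxy-4-methoxybenzaldehyde) | COc1ccc(C=O)cc1O | starting material
9 | methyltriphenylphosphonium bromide | C[P+](c1ccccc1)(c1ccccc1)c1ccccc1.[Br-] | starting material
10 | methylenetriphenylphosphorane (not isolated) | C=P(c1ccccc1)(c1ccccc1)c1ccccc1 | intermediate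
11 | 2-methoxy-5-vinylphenol | COc1ccc(C=C)cc1O | intermediate
12 | 9-{2-[3-(9-borabicyclo[3.3.1]nonan-9-yloxy)-4-methoxyphenyl]ethyl}-9-borabicyclo[3.3.1]nonane (not isolated) | COc1ccc(CCB2C3CCCC2CCC3)cc1OB1C2CCCC1CCC2 | intermediate
13 | methyl 7-[2-(3-hydroxy-4-methoxyphenyl)ethyl]-3-methoxydibenzofuran-1-carboxylate | COC(=O)c1cc(OC)cc2oc3cc(CCc4ccc(OC)c(O)c4)ccc3c12 | intermediate
14 | trichloroethylene | ClC=C(Cl)Cl | starting material
15 | dichloroacetylene (not isolated) | ClC#CCl | intermediate
16 | methyl 7-(2-{3-[(E)-1,2-dichloroethenyloxy]-4-methoxyphenyl}ethyl)-3-methoxydibenzofuran-1-carboxylate | COC(=O)c1cc(OC)cc2oc3cc(CCc4ccc(OC)c(O/C(Cl)=C\Cl)c4)ccc3c12 | intermediate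
17 | [7-(2-{3-[(E)-1,2-dichloroethenyloxy]-4-methoxyphenyl}ethyl)-3-methoxydibenzofuran-1-yl]methanol | OCc1cc(OC)cc2oc3cc(CCc4ccc(OC)c(O/C(Cl)=C\Cl)c4)ccc3c12 | intermediate
18 | dilithium salt of 19 (lithium alkoxide, lithium acetylide; not isolated) | [Li]OCc1cc(OC)cc2oc3cc(CCc4ccc(OC)c(OC#C[Li])c4)ccc3c12 | intermediate
19 | {7-[2-(3-ethynyloxy-4-methoxyphenyl)ethyl]-3-methoxydibenzofuran-1-yl}methanol | OCc1cc(OC)cc2oc3cc(CCc4ccc(OC)c(OC#C)c4)ccc3c12 | intermediate
20 | {7-[2-(3-ethynyloxy-4-methoxyphenyl)ethyl]-3-methoxydibenzofuran-1-yl}methyl methanesulfonate (not isolated) | CS(=O)(=O)OCc1cc(OC)cc2oc3cc(CCc4ccc(OC)c(OC#C)c4)ccc3c12 | intermediate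
21 | 1-(chloromethyl)-7-[2-(3-ethynyloxy-4-methoxyphenyl)ethyl]-3-methoxydibenzofuran | ClCc1cc(OC)cc2oc3cc(CCc4ccc(OC)c(OC#C)c4)ccc3c12 | intermediate
22 | coumalic acid (2-oxo-2H-pyran-5-carboxylic acid) | OC(=O)C1=COC(=O)C=C1 | starting material
23 | coumalyl chloride (2-oxo-2H-pyran-5-carbonyl chloride) | ClC(=O)C1=COC(=O)C=C1 | intermediate
24 | ({7-[2-(3-ethynyloxy-4-methoxyphenyl)ethyl]-3-methoxydibenzofuran-1-yl}methyl)zinc chloride (not isolated) | Cl[Zn]Cc1cc(OC)cc2oc3cc(CCc4ccc(OC)c(OC#C)c4)ccc3c12 | intermediate
25 | 5-({7-[2-(3-ethynyloxy-4-methoxyphenyl)ethyl]-3-methoxydibenzofuran-1-yl}acetyl)-2H-pyran-2-one (key-step precursor) | COc1cc(CC(=O)C2=COC(=O)C=C2)c2c(c1)oc1cc(CCc3ccc(OC)c(OC#C)c3)ccc12 | intermediate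
26 | macrocyclic 2-oxabicyclo[2.2.2]octa-5,7-dien-3-one cycloadduct (racemic; the two bridgehead centres are fixed relative to each other by the bicycle; not isolated) | COc1cc2c3c(c1)oc1cc(ccc13)CCc1ccc(OC)c(c1)OC1=CC3OC(=O)C1C=C3C(=O)C2 | intermediate
27 | macrocyclic bridge ketone of asterelin A dimethyl ether (key-step product) | COc1cc2c3c(c1)oc1cc(ccc13)CCc1ccc(OC)c(c1)Oc1ccc(cc1)C(=O)C2 | intermediate
28 | asterelin A dimethyl ether | COc1cc2c3c(c1)oc1cc(ccc13)CCc1ccc(OC)c(c1)Oc1ccc(cc1)CC2 | intermediate
29 | asterelin A | Oc1cc2c3c(c1)oc1cc(ccc13)CCc1ccc(O)c(c1)Oc1ccc(cc1)CC2 | target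

Total step count: 15 (13 on the main line plus two one-step branches, steps 5 and 11).
Longest linear sequence: 13 steps (steps 1–4, 6–10, 12–15).

Steps most likely to fail

1. Step 13. Intermolecular cycloaddition (oligomerisation) or heat- and acid-induced loss of the aryloxyacetylene may outrun the entropically slow 18-membered closure, and ring strain may shift the regiochemistry towards the less strained meta-bridged mode. The fallback gives up the pyrone route and makes the diaryl ether and the macrocycle separately; it sets out from phenol 13 and returns at 28. Nucleophilic aromatic substitution of 13 on 4-fluorobenzaldehyde (K2CO3, DMF, 120 °C) should give methyl 7-{2-[3-(4-formylphenoxy)-4-methoxyphenyl]ethyl}-3-methoxydibenzofuran-1-carboxylate F1. LiAlH4 (THF, 0 °C) would reduce ester and aldehyde to [7-(2-{3-[4-(hydroxymethyl)phenoxy]-4-methoxyphenyl}ethyl)-3-methoxydibenzofuran-1-yl]methanol F2, and MnO2 (CH2Cl2) would oxidise both benzylic alcohols to 7-{2-[3-(4-formylphenoxy)-4-methoxyphenyl]ethyl}-3-methoxydibenzofuran-1-carbaldehyde F3. Intramolecular McMurry coupling (TiCl4, Zn, pyridine, THF, reflux, slow addition) would then close the 18-membered ring as the macrocyclic stilbene F4 (E/Z mixture, the geometry being erased next), and H2, Pd/C (EtOAc) would saturate it to 28.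

2. Step 12. Proton transfer from the acetylenic C–H to the benzylic zinc reagent during the insertion, or conjugate addition of the zinc reagent to C6 of the pyrone, may compete with acylation. The fallback avoids any carbanionic benzyl species; it sets out from chloride 21 and returns at 25. A carbonylative Stille coupling of 21 with CO (1 atm) and 5-(trimethylstannyl)-2H-pyran-2-one F5 (prepared from commercial 5-bromo-2H-pyran-2-one, Me3SnSnMe3 and Pd(PPh3)4) under PdCl2(PPh3)2 catalysis in THF at 50 °C should give ketone 25 directly, the carbonyl carbon then coming from CO.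

3. Step 4. Displacement of the unactivated fluoride may need temperatures at which the ester is cleaved irreversibly or the electron-rich bis-phenoxide decomposes. The fallback closes the furan by C–H oxidation instead of substitution; it sets out from bromide 2 and returns at 7 through 6. Suzuki–Miyaura coupling of 2 with (4-chlorophenyl)boronic acid (Pd(PPh3)4, K2CO3, DME/H2O) should give methyl 2-(4-chlorophenyl)-3,5-dimethoxybenzoate F6, and BBr3 would give methyl 2-(4-chlorophenyl)-3,5-dihydroxybenzoate F7. A phenol-directed aerobic C–H activation/C–O cyclisation (Pd(OAc)2, 4,5-diazafluoren-9-one, K2CO3, mesitylene, air, 120 °C) onto either of the two equivalent ortho positions of the chlorophenyl ring would then give phenoxide 6, methylated in the pot with MeI to 7.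

Further compounds

F1 | step 13 | methyl 7-{2-[3-(4-formylphenoxy)-4-methoxyphenyl]ethyl}-3-methoxydibenzofuran-1-carboxylate | COC(=O)c1cc(OC)cc2oc3cc(CCc4ccc(OC)c(Oc5ccc(C=O)cc5)c4)ccc3c12
F2 | step 13 | [7-(2-{3-[4-(hydroxymethyl)phenoxy]-4-methoxyphenyl}ethyl)-3-methoxydibenzofuran-1-yl]methanol | OCc1cc(OC)cc2oc3cc(CCc4ccc(OC)c(Oc5ccc(CO)cc5)c4)ccc3c12
F3 | step 13 | 7-{2-[3-(4-formylphenoxy)-4-methoxyphenyl]ethyl}-3-methoxydibenzofuran-1-carbaldehyde | O=Cc1cc(OC)cc2oc3cc(CCc4ccc(OC)c(Oc5ccc(C=O)cc5)c4)ccc3c12
F4 | step 13 | macrocyclic stilbene (asterelin A dimethyl ether with a CH=CH bridge between dibenzofuran C1 and ring D; E/Z mixture) | COc1cc2c3c(c1)oc1cc(ccc13)CCc1ccc(OC)c(c1)Oc1ccc(cc1)C=C2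
F5 | step 12 | 5-(trimethylstannyl)-2H-pyran-2-one | C[Sn](C)(C)C1=COC(=O)C=C1
F6 | step 4 | methyl 2-(4-chlorophenyl)-3,5-dimethoxybenzoate | COC(=O)c1cc(OC)cc(OC)c1-c1ccc(Cl)cc1
F7 | step 4 | methyl 2-(4-chlorophenyl)-3,5-dihydroxybenzoate | COC(=O)c1cc(O)cc(O)c1-c1ccc(Cl)cc1
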